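The runs were generated by integration for substances that don't exist, noise included.

By 90.0 min of stirring, Thursday's flask with 5.5 mM of initiator and Monday's with 22 mM read 81% and 81% of target, each reading with a scatter of 1.5 percentage points. At 8.00 min the same two flasks read 42% and 65%, so the runs differ early, but their last readings agree within that scatter, and we look for the end in the amounts charged.

| flask | substrate | partner | initiator | remark | time |
|---|---|---|---|---|---|
| Thursday's | 0.11 M (in portions, 2) | 0.104 M | 5.5 mM | run made earlier; portions every 3.0 min |  |
| Monday's | 0.11 M (in portions, 2) | 0.104 M | 22 mM | run made earlier; portions every 3.0 min |  |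
| larch | 0.11 M (in portions, 2) | 0.104 M | 11 mM | the portions of substrate follow each other after 3.0 min, the first at the start | 2.0 h |
| birch | 0.11 M | 0.104 M | 11 mM | everything together at the start | 1.0 h |

| Thursday's: time / min | Thursday's: target / % | Monday's: time / min | Monday's: target / % |
|---|---|---|---|
| 8.00 | 42 | 8.00 | 65 |
| 12.0 | 53 | 12.0 | 74 |
| 20.0 | 66 | 20.0 | 78 |
| 40.0 | 75 | 40.0 | 83 |
| 60.0 | 78 | 60.0 | 80 |
| 90.0 | 81 | 90.0 | 81 |

(scatter of a reading: 1.5 percentage points)

- percent here means substrate units held: one ended chains counts as two
- what was read earlier has a scatter of 1.5 percentage points, one standard deviation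
- reactions considered so far: partner + first chain carrier -> target + second chain carrier; substrate + second chain carrier -> by-product + first chain carrier; partner -> decomposition product; initiator -> 2 initiating radical; partner <-> dormant form; substrate + initiating radical -> capped initiator + first chain carrier; 2 first chain carrier -> ended chains

- the flask that ends with the higher amount of target, in percent of the substrate charged, or "neither" when 2 percentage points or less lies between them (larch / birch / neither)
- final target, as a percentage of the substrate charged, in larch
- final target, as a percentage of the substrate charged, in birch

We write the balance of partner, the smaller charge at 0.104 M against 0.11 M of substrate. Each target takes one partner, so c(target) cannot pass 94.5% of the substrate charged, yet the last readings stand below that ceiling. Two amounts therefore matter: the last reading, 0.0891 M of target, and the 0.104 M of partner charged. Their ratio, the partner yield 85.7%, is the share of charged partner that stands as target at that reading.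

Larch and birch carry the same partner and substrate, and their 11 mM of initiator lies between the charges of the two runs, so our reckoning gives 81.0% for larch. Birch stops at 60 min, when Thursday's and Monday's flasks read 78% and 80%, and we expect it within 2 points of larch.

The forecast says 81% for larch, 80% for birch and neither, holding that “Dosing hardly matters”.

Larch and birch each end at 83.1%, so the answer is neither.

    partner + first chain carrier → target + second chain carrier (k = 5080 L mol⁻¹ s⁻¹)
    substrate + second chain carrier → by-product + first chain carrier (k = 1740 L mol⁻¹ s⁻¹)
    partner → decomposition product (k = 4.09 × 10⁻⁷ s⁻¹)
    initiator → 2 initiating radical (k = 6.96 × 10⁻⁴ s⁻¹)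
    partner ⇌ dormant form (K = 4.70, k = 1.81 × 10⁻⁴ s⁻¹)
    substrate + initiating radical → capped initiator + first chain carrier (k = 1.71 × 10⁵ L mol⁻¹ s⁻¹)
    2 first chain carrier → ended chains (k = 5.60 × 10⁷ L mol⁻¹ s⁻¹)

In birch at 1.00 h, 0.00997 M of dormant form stands and 2.51% of the partner charge is left, with a partner yield of 87.9%. The outcome moves with the partner charge: a birch flask with 0.026 M of partner has partner as its limiting reagent, with 1.5% left. The yield read earlier, 85.7%, gives that flask 20.3%, and it ends at 21.0%.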